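The target is cut at the bond between the oxirane carbon C2, which is quaternary, benzylic and bonded to the ring oxygen, and its exocyclic CH2O arm. The C2–H parent, an (R)-aryloxirane, is acidic at exactly that carbon, so lithiation and trapping with formaldehyde give the C2–CH2 bond and the quaternary stereocentre with retention; the benzene and oxirane rings are already in place. Because both primary CH2O arms carry the same acyl group, the anhydride esterifies both alkoxides in the same flask. The precursor 8 bears a free benzylic alcohol and a TIPS aryl ether, which has no acidic C–H and later permits fluoride-triggered angeloylation without acid or oxidant.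

Key step: step 6

Assumptions and remarks on the chemistry:
- Formaldehyde is used as the monomer, obtained by cracking paraformaldehyde into cold THF and used at once.
- The geometry at the oxirane carbon is the same from 8 to 18. The descriptor is R in 8, 12, 14 and 18 and S in 13 only because the CIP rank of the exocyclic arm changes (CH2OLi < ring CH2 < CH2O-acyl).
- Oxirane-containing compounds (8, 14, 18) are purified on triethylamine-deactivated silica.
- The anhydride carries two acyl groups but transfers only one per molecule, so step 5 consumes two molecules of acid 9 and step 6 consumes two molecules of anhydride 10.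

Step 1
Reactants: 1 methyl 4-bromo-3-hydroxybenzoate
Product: 2 methyl 4-bromo-3-[(triisopropylsilyl)oxy]benzoate
Conditions: i-Pr3SiCl (1.2 equiv), imidazole (2.5 equiv), DMF, 23 °C
Reagents that add atoms: chlorotriisopropylsilane, CC(C)[Si](Cl)(C(C)C)C(C)C
Why: Imidazole-promoted O-silylation of the acidic phenol should be fast, and the bulky triisopropylsilyl ether is the aryl ether most resistant to base and to oxygen-to-carbon silyl shifts in the organolithium steps that follow.

Step 2
Reactants: 2 methyl 4-bromo-3-[(triisopropylsilyl)oxy]benzoate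
Product: 3 {4-bromo-3-[(triisopropylsilyl)oxy]phenyl}methanol
Conditions: i-Bu2AlH (2.5 equiv), CH2Cl2, −78 → 0 °C; aq potassium sodium tartrate
Reagents that add atoms: none
Why: Hydride reduction of the methyl ester to the primary alcohol with i-Bu2AlH should leave the aryl bromide and the aryl silyl ether untouched.

Step 3
Reactants: 3 {4-bromo-3-[(triisopropylsilyl)oxy]phenyl}methanol; 4 2-chloro-N-methoxy-N-methylacetamide
Product: 6 2-chloro-1-[4-(hydroxymethyl)-2-[(triisopropylsilyl)oxy]phenyl]ethan-1-one, via aryllithium alkoxide 5 (not isolated)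
Conditions: n-BuLi (2.1 equiv), THF, −78 °C; then 4 (1.3 equiv), −78 → −40 °C; aq NH4Cl
Reagents that add atoms: none
Why: Deprotonation of the hydroxyl group and bromine–lithium exchange give the aryllithium, which acylates once on the N-methoxy-N-methylamide (Weinreb ketone synthesis, which stops at the ketone stage), while −78 °C and the bulk of the TIPS group should hold back a retro-Brook shift of silicon to the lithiated carbon.

Step 4
Reactants: 6 2-chloro-1-[4-(hydroxymethyl)-2-[(triisopropylsilyl)oxy]phenyl]ethan-1-one
Product: 8 {4-[(2R)-oxiran-2-yl]-3-[(triisopropylsilyl)oxy]phenyl}methanol, via chlorohydrin 7 (not isolated)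
Conditions: RuCl(p-cymene)[(S,S)-TsDPEN] (1 mol %), HCO2H/Et3N (5:2), EtOAc, 25 °C; aqueous wash, then crude 7, KOt-Bu (1.2 equiv), THF, −20 °C
Reagents that add atoms: none
Why: Noyori–Ikariya asymmetric transfer hydrogenation with the (S,S)-TsDPEN catalyst should deliver hydride to the ketone face that gives (S)-alcohols from aryl methyl ketones, which here is the (R)-chlorohydrin because CH2Cl outranks the aryl group, and the alkoxide then closes the oxirane by intramolecular Williamson substitution (3-exo-tet) at CH2Cl without touching the stereocentre, the bulky base sparing the aryl silyl ether.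

Step 5
Reactants: 9 (R)-2-methylbutanoic acid
Product: 10 (R)-2-methylbutanoic anhydride
Conditions: N,N'-dicyclohexylcarbodiimide (0.5 equiv per acid), CH2Cl2, 0 → 23 °C; filter, distil
Reagents that add atoms: a second molecule of (R)-2-methylbutanoic acid 9, CC[C@@H](C)C(=O)O
Why: Carbodiimide dehydration joins two molecules of the acid through an O-acylisourea to give the symmetric anhydride without base, so the α-stereocentre should not epimerise.

Step 6
Reactants: 8 {4-[(2R)-oxiran-2-yl]-3-[(triisopropylsilyl)oxy]phenyl}methanol; 10 (R)-2-methylbutanoic anhydride; 11 formaldehyde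
Product: 14 [(2R)-2-[4-[[(2R)-2-methylbutanoyl]oxymethyl]-2-[(triisopropylsilyl)oxy]phenyl]oxiran-2-yl]methyl (2R)-2-methylbutanoate, via dilithio oxirane 12 (not isolated), via dilithium dialkoxide 13 (not isolated)
Conditions: s-BuLi (2.3 equiv), TMEDA (2.5 equiv), THF, −98 °C, 15 min; CH2O (monomer in THF, 1.5 equiv), −98 °C; 10 (3.5 equiv), −98 → −30 °C; aq NaHCO3
Reagents that add atoms: a second molecule of (R)-2-methylbutanoic anhydride 10, CC[C@@H](C)C(=O)OC(=O)[C@H](C)CC
Why: s-BuLi/TMEDA removes the hydroxyl proton and then the oxirane C2–H, which is benzylic, bonded to the ring oxygen and part of a strained ring, to give the pyramidal oxiranyllithium 12. 12 adds as a carbon nucleophile to monomeric formaldehyde to give dialkoxide 13, and two molecules of the anhydride then acylate the two lithium alkoxides, so the step forms the C2–CH2 bond and two ester C–O bonds and closes no ring. The closest known reaction type is the α-lithiation of enantioenriched styrene oxides with s-BuLi/TMEDA in THF at −98 °C followed by trapping with aldehydes or ketones, applied here to an aryl oxirane that carries a lithium alkoxide and an ortho silyloxy group. The new quaternary stereocentre is controlled by the C2–Li bond, which is configurationally stable at −98 °C and is substituted with retention, so (R)-8 should give (R)-14 (the descriptor stays R because CH2O-acyl outranks the ring CH2). The step needs chemoselective removal of the oxirane C–H, and the substrate secures it because the TIPS aryl ether and the benzylic lithium alkoxide offer no other activated C–H and no strong directing group for ring metalation, while −98 °C and the bulk of TIPS hold back silyl shift from oxygen to carbon and α-elimination of the carbenoid. Acylation while the mixture is still cold traps the primary alkoxide.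

Step 7
Reactants: 14 [(2R)-2-[4-[[(2R)-2-methylbutanoyl]oxymethyl]-2-[(triisopropylsilyl)oxy]phenyl]oxiran-2-yl]methyl (2R)-2-methylbutanoate; 15 angelic acid
Product: 18 [(2R)-2-[2-[[(Z)-2-methylbut-2-enoyl]oxy]-4-[[(2R)-2-methylbutanoyl]oxymethyl]phenyl]oxiran-2-yl]methyl (2R)-2-methylbutanoate, via mixed anhydride 16 (not isolated), via ammonium phenoxide 17 (not isolated)
Conditions: 15 (2.5 equiv), 2,4,6-Cl3C6H2COCl (2.5 equiv), Et3N (2.6 equiv), THF, 0 °C (second flask, gives 16); 14, Bu4NF (1.05 equiv), THF, −40 °C, 10 min (gives 17); then add 16, −40 → 0 °C; aq NH4Cl wash, cold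
Reagents that add atoms: none
Why: Fluoride cleaves the aryl O–Si bond much faster than it attacks the alkyl esters, and the resulting ammonium phenoxide is acylated at the less hindered enoyl carbonyl of the Yamaguchi-type mixed anhydride at low temperature without a nucleophilic catalyst, which should avoid Z-to-E isomerisation by conjugate addition, keep acid and oxidant away from the 2-aryl oxirane and never leave the free ortho-hydroxyaryl oxirane to be isolated.

Compound list
1 | methyl 4-bromo-3-hydroxybenzoate | COC(=O)c1ccc(Br)c(O)c1 | starting material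
2 | methyl 4-bromo-3-[(triisopropylsilyl)oxy]benzoate | COC(=O)c1ccc(Br)c(O[Si](C(C)C)(C(C)C)C(C)C)c1 | intermediate
3 | {4-bromo-3-[(triisopropylsilyl)oxy]phenyl}methanol | OCc1ccc(Br)c(O[Si](C(C)C)(C(C)C)C(C)C)c1 | intermediate
4 | 2-chloro-N-methoxy-N-methylacetamide | CON(C)C(=O)CCl | starting material
5 | lithium {4-lithio-3-[(triisopropylsilyl)oxy]phenyl}methanolate (aryllithium alkoxide, formed in the flask) | [Li]OCc1ccc([Li])c(O[Si](C(C)C)(C(C)C)C(C)C)c1 | intermediate
6 | 2-chloro-1-[4-(hydroxymethyl)-2-[(triisopropylsilyl)oxy]phenyl]ethan-1-one | OCc1ccc(C(=O)CCl)c(O[Si](C(C)C)(C(C)C)C(C)C)c1 | intermediate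
7 | (1R)-2-chloro-1-[4-(hydroxymethyl)-2-[(triisopropylsilyl)oxy]phenyl]ethan-1-ol (chlorohydrin, formed in the flask) | OCc1ccc([C@@H](O)CCl)c(O[Si](C(C)C)(C(C)C)C(C)C)c1 | intermediate
8 | {4-[(2R)-oxiran-2-yl]-3-[(triisopropylsilyl)oxy]phenyl}methanol, i.e. (R)-2-[4-(hydroxymethyl)-2-(triisopropylsilyloxy)phenyl]oxirane | OCc1ccc([C@@H]2CO2)c(O[Si](C(C)C)(C(C)C)C(C)C)c1 | intermediate
9 | (R)-2-methylbutanoic acid | CC[C@@H](C)C(=O)O | starting material
10 | (R)-2-methylbutanoic anhydride | CC[C@@H](C)C(=O)OC(=O)[C@H](C)CC | intermediate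
11 | formaldehyde (monomer from paraformaldehyde) | C=O | starting material
12 | lithium {4-[(2R)-2-lithiooxiran-2-yl]-3-[(triisopropylsilyl)oxy]phenyl}methanolate (C–Li in the place of the oxirane C2–H of 8, formed in the flask) | [Li]OCc1ccc([C@]2([Li])CO2)c(O[Si](C(C)C)(C(C)C)C(C)C)c1 | intermediate
13 | dilithium salt of {(2S)-2-[4-(hydroxymethyl)-2-[(triisopropylsilyl)oxy]phenyl]oxiran-2-yl}methanol (same geometry at C2 as 12 and 14, formed in the flask) | [Li]OCc1ccc([C@]2(CO[Li])CO2)c(O[Si](C(C)C)(C(C)C)C(C)C)c1 | intermediate
14 | [(2R)-2-[4-[[(2R)-2-methylbutanoyl]oxymethyl]-2-[(triisopropylsilyl)oxy]phenyl]oxiran-2-yl]methyl (2R)-2-methylbutanoate | CC[C@@H](C)C(=O)OCc1ccc([C@]2(COC(=O)[C@H](C)CC)CO2)c(O[Si](C(C)C)(C(C)C)C(C)C)c1 | intermediate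
15 | angelic acid, (Z)-2-methylbut-2-enoic acid | C/C=C(/C)C(=O)O | starting material
16 | (Z)-2-methylbut-2-enoic 2,4,6-trichlorobenzoic anhydride (formed in a second flask, used as solution) | C/C=C(/C)C(=O)OC(=O)c1c(Cl)cc(Cl)cc1Cl | intermediate
17 | tetrabutylammonium 5-[[(2R)-2-methylbutanoyl]oxymethyl]-2-[(2R)-2-[[(2R)-2-methylbutanoyl]oxymethyl]oxiran-2-yl]phenolate (formed in the flask) | CCCC[N+](CCCC)(CCCC)CCCC.CC[C@@H](C)C(=O)OCc1ccc([C@]2(COC(=O)[C@H](C)CC)CO2)c([O-])c1 | intermediate
18 | [(2R)-2-[2-[[(Z)-2-methylbut-2-enoyl]oxy]-4-[[(2R)-2-methylbutanoyl]oxymethyl]phenyl]oxiran-2-yl]methyl (2R)-2-methylbutanoate (CNP0166772.1) | C/C=C(/C)C(=O)Oc1cc(COC(=O)[C@H](C)CC)ccc1[C@]1(COC(=O)[C@H](C)CC)CO1 | target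

Total step count: 7. Longest linear sequence: 6 steps (1, 2, 3, 4, 6, 7); step 5 is a one-step side branch.

The three steps most likely to fail, riskiest first:

Step 6. What may go wrong: metalation at a site other than the oxirane C–H, α-elimination or silyl shift of the oxiranyllithium before it is trapped, or addition of the alkoxides to excess formaldehyde followed by acylation of the hemiformals. The fallback sets out from 3 and comes back at 14. Compound 3 is converted as in step 3 into aryllithium 5, which is quenched with 2-isopropoxy-4,4,5,5-tetramethyl-1,3,2-dioxaborolane to give {4-(4,4,5,5-tetramethyl-1,3,2-dioxaborolan-2-yl)-3-[(triisopropylsilyl)oxy]phenyl}methanol F1. Suzuki–Miyaura coupling of this boronate with 2-bromoprop-2-en-1-ol (Pd(dppf)Cl2, K3PO4, THF/H2O, 50 °C) gives 2-[4-(hydroxymethyl)-2-[(triisopropylsilyl)oxy]phenyl]prop-2-en-1-ol F2. Sharpless asymmetric epoxidation (Ti(Oi-Pr)4, L-(+)-diisopropyl tartrate, t-BuOOH, 4 Å molecular sieves, CH2Cl2, −20 °C) delivers oxygen to the alkene face that leads to (S)-glycidol from allyl alcohol and should give {(2S)-2-[4-(hydroxymethyl)-2-[(triisopropylsilyl)oxy]phenyl]oxiran-2-yl}methanol F3. Acylation of both hydroxyl groups with 10 (Et3N, catalytic 4-dimethylaminopyridine, CH2Cl2, 0 °C) then gives 14. The quaternary centre is set here by reagent-controlled epoxidation of a 2-aryl allylic alcohol instead of by an organolithium.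

Step 4. What may go wrong: poor facial selectivity in the hydride transfer because the bulky ortho silyloxy group twists the aryl ketone, or migration or loss of the silyl group while the chlorohydrin alkoxide closes. The fallback sets out from 3 and comes back at 8. Aryllithium 5, made from 3 as in step 3, is formylated with DMF to give 4-(hydroxymethyl)-2-[(triisopropylsilyl)oxy]benzaldehyde F4. Corey–Chaykovsky methylenation (Me3S+ I−, KN(SiMe3)2, THF, −10 °C) gives racemic {4-(oxiran-2-yl)-3-[(triisopropylsilyl)oxy]phenyl}methanol F5. Hydrolytic kinetic resolution with (R,R)-(salen)Co(OAc), the acetate of the trivalent cobalt complex of N,N'-bis(3,5-di-tert-butylsalicylidene)cyclohexane-1,2-diamine, and water (0.55 equiv) in THF at 0 → 23 °C should hydrolyse the (S)-oxirane to (1S)-1-[4-(hydroxymethyl)-2-[(triisopropylsilyl)oxy]phenyl]ethane-1,2-diol F6 and leave 8. Selectivity is then decided at the unhindered CH2 terminus, and the enantiomeric purity of 8 can be raised by running to higher conversion.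

Step 7. What may go wrong: isomerisation of the (Z)-enoyl group to the (E)-isomer during acyl transfer, or incomplete acylation of the hindered phenoxide. The fallback sets out from 14 and comes back at 18. Compound 14 is desilylated as in step 7 (Bu4NF, THF, −40 °C) and the phenoxide is acylated with the 2,4,6-trichlorobenzoyl mixed anhydride of 2-[bis(2,2,2-trifluoroethoxy)phosphoryl]propanoic acid to give 5-[[(2R)-2-methylbutanoyl]oxymethyl]-2-[(2R)-2-[[(2R)-2-methylbutanoyl]oxymethyl]oxiran-2-yl]phenyl 2-[bis(2,2,2-trifluoroethoxy)phosphoryl]propanoate F7, a mixture of epimers at the phosphonate-bearing carbon. Still–Gennari olefination (KN(SiMe3)2, 18-crown-6, THF, −78 °C, then acetaldehyde) should give 18. The Z double bond is then built under kinetic control after the acyl transfer, so no preformed angeloyl donor has to survive the acylation.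

Further compounds
F1 | step 6 | {4-(4,4,5,5-tetramethyl-1,3,2-dioxaborolan-2-yl)-3-[(triisopropylsilyl)oxy]phenyl}methanol | OCc1ccc(B2OC(C)(C)C(C)(C)O2)c(O[Si](C(C)C)(C(C)C)C(C)C)c1
F2 | step 6 | 2-[4-(hydroxymethyl)-2-[(triisopropylsilyl)oxy]phenyl]prop-2-en-1-ol | C=C(CO)c1ccc(CO)cc1O[Si](C(C)C)(C(C)C)C(C)C
F3 | step 6 | {(2S)-2-[4-(hydroxymethyl)-2-[(triisopropylsilyl)oxy]phenyl]oxiran-2-yl}methanol | OCc1ccc([C@]2(CO)CO2)c(O[Si](C(C)C)(C(C)C)C(C)C)c1
F4 | step 4 | 4-(hydroxymethyl)-2-[(triisopropylsilyl)oxy]benzaldehyde | O=Cc1ccc(CO)cc1O[Si](C(C)C)(C(C)C)C(C)C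
F5 | step 4 | racemic {4-(oxiran-2-yl)-3-[(triisopropylsilyl)oxy]phenyl}methanol | OCc1ccc(C2CO2)c(O[Si](C(C)C)(C(C)C)C(C)C)c1
F6 | step 4 | (1S)-1-[4-(hydroxymethyl)-2-[(triisopropylsilyl)oxy]phenyl]ethane-1,2-diol | OCc1ccc([C@H](O)CO)c(O[Si](C(C)C)(C(C)C)C(C)C)c1
F7 | step 7 | 5-[[(2R)-2-methylbutanoyl]oxymethyl]-2-[(2R)-2-[[(2R)-2-methylbutanoyl]oxymethyl]oxiran-2-yl]phenyl 2-[bis(2,2,2-trifluoroethoxy)phosphoryl]propanoate | CC(C(=O)Oc1cc(COC(=O)[C@H](C)CC)ccc1[C@]1(COC(=O)[C@H](C)CC)CO1)P(=O)(OCC(F)(F)F)OCC(F)(F)F
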